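Late in the north-east run, between 5.00 h and 12.0 h, electrophile falls with a first-order constant of 0.0551 h⁻¹. That is lower than the 0.0645 h⁻¹ read over the first 2.50 h. The reckoning below follows that fall out to 40 h.

in all of them: electrophile 10 mM

| charge | nucleophile | buffer base | buffer acid | protic impurity | remark | time |
|---|---|---|---|---|---|---|
| north-east | 15 mM | 20 mM | 1 mM | 10 mM | the very flask that is asked about, followed so far |  |
| flask | 15.0 mM | 20.0 mM | 1.00 mM | 10.0 mM |  | 40 h |

north-east run (percent of the electrophile charged)

| time / h | electrophile / % | target / % |
|---|---|---|
| 2.50 | 85.1 | 11.0 |
| 5.00 | 72.5 | 19.6 |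
| 8.00 | 60.8 | 27.7 |
| 10.0 | 55.1 | 31.8 |
| 12.0 | 49.3 | 35.2 |

(standard deviation of a reading: 0.3 percentage points)

- part of the electrophile that has reacted at 40 h
- pH of the solution at 40 h

- the numbers in the tables scatter with a standard deviation of 0.3 percentage points
- the earlier runs do not show the pH; that part of a forecast is a guess

1. Main step by itself. At 12.0 h target makes up 69.4% of the electrophile lost, a reading. With nucleophile in excess, the step is pseudo-first-order, and that share of the starting constant, 0.0448 h⁻¹, gives 83.3% reacted at 40 h.

2. One more path. The remaining loss is taken here to be reaction with protic impurity. It restores the full 0.0645 h⁻¹ and lifts the figure to 92.4%.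

3. The rest is a correction. Each path slows in proportion to its partner, and electrophile consumed takes nucleophile and protic impurity in the shares above. The squared target share over the nucleophile charge, plus the squared remainder over the impurity charge, times the electrophile charge, gives 41.5%. This is the slowing fraction, the part of the starting constant lost once the entire electrophile charge is consumed.

4. Correction applied. From 12.0 h onward, consumption lies between the 50.7% read there and the full charge, with a midpoint of 75.4%. The constant is then 0.0444 h⁻¹. Starting from the 49.3% still present, the reckoning here gives 85.8% reacted. The earlier runs show no pH, so it gives no pH.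

5. The forecast says 85% (78% to 90%), lower than the figure here. For the pH it says 7.5 (5.5 to 9.5), with the caution “The pKa is unknown”.

6. The flask gives 85.6% reacted, inside the forecast's range, and pH 10.1, above its high end, with buffer base at 68.8% and buffer acid at 723% of own charge.

    protonated nucleophile ⇌ nucleophile + acid, settled at all times (K = 1.60 × 10⁻⁹ M)
    electrophile + protic impurity → quenched substrate (k = 1.30 L mol⁻¹ h⁻¹)
    electrophile + nucleophile → acid + target + leaving group (k = 3.70 L mol⁻¹ h⁻¹)
    target ⇌ isomer of the product (K = 0.150, k = 0.0560 h⁻¹)
    buffer acid ⇌ buffer base + acid, settled at all times (K = 1.60 × 10⁻¹⁰ M)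

At 85.6% consumed, the slowing fraction leaves this flask a constant of 0.0416 h⁻¹. In the neighbour flask with 9.0 mM of nucleophile, the main path scales with its charge, so the starting constant becomes 0.0466 h⁻¹. Its own target share is then 57.7% and its own slowing fraction 54.9%. Taking off half of that fall, 0.0128 h⁻¹, gives 74.1% reacted, and that neighbour flask gives 72.2%.

Readings and results stem from a simulated flask for substances that don't exist; scatter was added.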